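**Plan**

1. Numbering (eremophilane): ring A = C1–C5 and C10 (O on C3, methyl C15 on C4, methyl C14 on quaternary C5); ring B = C5–C10 (C8 ketone, C11 carbinol carbon on C7).
2. Cuts, last-formed first: the ester C–O bond at C3; the C11–O bond (hydration of a C7 isopropenyl group); C6=C7, which opens ring B; C9–C10 (mesityl oxide onto a C10 ketone); C5–C6 and C4–C15 (acetal carbon and methyl onto a cyclohexenone); ring A into a silyloxy aldehyde and ethyl vinyl ketone.
3. Forward: ring A first (enamine Michael addition, aldol condensation), then its three stereocentres, then the C9–C7–C11 chain on C10, then ring B by C6–C7 bond formation, then hydration, desilylation and acylation.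
4. Key event: intramolecular aldol condensation of the C6 aldehyde with C7 of the C8 dienolate. It rests on C5 being quaternary (C6 cannot enolise and is the only acceptor), on C7 being the only nucleophilic carbon that reaches C6 through a six-membered ring, and on the C1 methylene γ to C8, which lets the C9=C10 isomers interconvert so that the whole mixture funnels into ring B and the finished cross-conjugated dienone.
5. Stereochemistry: C3 from catalyst control in the Michael addition; C4 (cuprate anti to the C3 silyloxy group) and C5 (electrophile anti to the C4 methyl) relayed from C3 by substrate control; the Z geometry of the acid from an anti-carbomagnesiation of propargyl alcohol.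

Key step: step 7

Remark: the enamine of the α-silyloxy aldehyde is assumed to react with the facial sense known for unbranched aldehydes; were it the opposite, the (R)-catalyst would be used in step 1.

**Route**

Step 1
Reactants: 1 (tert-butyldimethylsilyloxy)acetaldehyde; 2 pent-1-en-3-one
Product: 3 (2R)-2-(tert-butyldimethylsilyloxy)-5-oxoheptanal
Conditions: (S)-α,α-diphenylprolinol trimethylsilyl ether (10 mol %), ethyl 3,4-dihydroxybenzoate (20 mol %), neat, 4 °C
Reagents that add atoms: none
Why: Enamine-catalysed Michael addition of an aldehyde to a vinyl ketone, in which the E-enamine of 1 should add to 2 on the face remote from the diphenyl(silyloxy)methyl group of the catalyst and so set the future C3 centre as R.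

Step 2
Reactants: 3 (2R)-2-(tert-butyldimethylsilyloxy)-5-oxoheptanal
Product: 5 (4R)-4-(tert-butyldimethylsilyloxy)-2-methylcyclohex-2-en-1-one, via β-hydroxy ketone 4 (not isolated)
Conditions: p-TsOH·H2O (5 mol %), toluene, 40 °C
Reagents that add atoms: none
Why: Acid-catalysed intramolecular aldol condensation (6-(enolexo)-exo-trig), in which only the ethyl-side enol of the ketone can reach the aldehyde through a six-membered ring, and after which the silyloxy carbon is no longer α to a carbonyl group and should keep its configuration.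

Step 3
Reactants: 5 (4R)-4-(tert-butyldimethylsilyloxy)-2-methylcyclohex-2-en-1-one
Product: 6 tert-butyl{[(1R,2R)-2,3-dimethyl-4-(trimethylsilyloxy)cyclohex-3-en-1-yl]oxy}dimethylsilane
Conditions: MeLi, CuI, Et2O, 0 °C (Me2CuLi); then 5, TMSCl, THF, −78 °C; Et3N
Reagents that add atoms: lithium dimethylcuprate, [Li+].C[Cu-]C; chlorotrimethylsilane, C[Si](C)(C)Cl
Why: Cuprate conjugate addition with in situ silylation, in which the methyl group should enter the β-carbon anti to the adjacent silyloxy group (C4 methyl trans to the C3 oxygen) and TMSCl fixes the regiodefined tetrasubstituted enolate as its silyl enol ether.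

Step 4
Reactants: 6 tert-butyl{[(1R,2R)-2,3-dimethyl-4-(trimethylsilyloxy)cyclohex-3-en-1-yl]oxy}dimethylsilane
Product: 7 (2S,3R,4R)-4-(tert-butyldimethylsilyloxy)-2-(dimethoxymethyl)-2,3-dimethylcyclohexan-1-one
Conditions: HC(OMe)3, TMSOTf (10 mol %), CH2Cl2, −78 °C
Reagents that add atoms: trimethyl orthoformate, COC(OC)OC
Why: Lewis acid-mediated coupling of a silyl enol ether with an orthoester (Mukaiyama-type acetal aldol), in which the dimethoxycarbenium ion should attack axially and anti to the pseudoaxial C4 methyl group (held axial by A(1,2) strain with the C5 methyl), so that the quaternary C5 carries its methyl cis to the C4 methyl.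

Step 5
Reactants: 7 (2S,3R,4R)-4-(tert-butyldimethylsilyloxy)-2-(dimethoxymethyl)-2,3-dimethylcyclohexan-1-one; 8 4-methylpent-3-en-2-one (mesityl oxide)
Product: 11 1-[(1RS,2R,3R,4R)-4-(tert-butyldimethylsilyloxy)-2-(dimethoxymethyl)-1-hydroxy-2,3-dimethylcyclohexyl]-4-methylpent-3-en-2-one, via lithium dienolate 9 (not isolated), via cerium dienolate 10 (not isolated)
Conditions: 8, LiN(i-Pr)2, THF, −78 °C; CeCl3, −78 °C; then 7, −78 °C; AcOH, −78 °C
Reagents that add atoms: none
Why: Aldol addition of the kinetic methyl-side enolate of mesityl oxide to a hindered ketone, in which the weakly basic cerium enolate should suppress enolisation and retro-aldol cleavage, and the configuration of the new carbinol centre is of no consequence because it is removed in step 6.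

Step 6
Reactants: 11 1-[(1RS,2R,3R,4R)-4-(tert-butyldimethylsilyloxy)-2-(dimethoxymethyl)-1-hydroxy-2,3-dimethylcyclohexyl]-4-methylpent-3-en-2-one
Product: 13 (1R,5R,6R)-5-(tert-butyldimethylsilyloxy)-1,6-dimethyl-2-(4-methyl-2-oxopent-3-en-1-ylidene)cyclohexane-1-carbaldehyde as an E/Z mixture, via enone acetal 12 (not isolated)
Conditions: PPTS (20 mol %), H2O (3 equiv), toluene, 70 °C
Reagents that add atoms: water, O
Why: Acid-catalysed dehydration of the tertiary β-hydroxy ketone followed by hydrolysis of the dimethyl acetal under conditions mild enough for the secondary silyl ether, with the geometry of the new C9=C10 bond left uncontrolled on purpose.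

Step 7
Reactants: 13 (1R,5R,6R)-5-(tert-butyldimethylsilyloxy)-1,6-dimethyl-2-(4-methyl-2-oxopent-3-en-1-ylidene)cyclohexane-1-carbaldehyde
Product: 15 (4aR,5R,6R)-6-(tert-butyldimethylsilyloxy)-4a,5-dimethyl-3-(prop-1-en-2-yl)-5,6,7,8-tetrahydronaphthalen-2(4aH)-one, via bicyclic aldol 14 (not isolated)
Conditions: KOtBu (0.3 equiv), t-BuOH/THF, 0 °C to rt
Reagents that add atoms: none
Why: tert-Butoxide removes a γ-proton of the isopropylidene ketone to give the C7–C8 dienolate, whose α-carbon C7 adds to the non-enolisable C6 aldehyde, and E1cB loss of hydroxide from aldol 14 gives the C6=C7 bond in conjugation with the C8 ketone and the isopropenyl group. The closest known reaction type is the aldol condensation that ends a Robinson annulation, here with α-attack of a dienolate. Ring B closes in the 6-(enolendo)-exo-trig mode. No new stereocentre survives, since the two centres created in 14 are erased by dehydration and C3, C4 and C5 carry no acidic hydrogen. The step needs geometric convergence and site selectivity: reversible deprotonation at C1 interconverts the C9=C10 isomers so that both drain through the one that can cyclise, attack of C9 or C1 on the aldehyde would give four-membered rings, and the hindered base should avoid retro-Claisen loss of the formyl group from C5.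

Step 8
Reactants: 15 (4aR,5R,6R)-6-(tert-butyldimethylsilyloxy)-4a,5-dimethyl-3-(prop-1-en-2-yl)-5,6,7,8-tetrahydronaphthalen-2(4aH)-one
Product: 17 (4aR,5R,6R)-6-(tert-butyldimethylsilyloxy)-3-(2-hydroxypropan-2-yl)-4a,5-dimethyl-5,6,7,8-tetrahydronaphthalen-2(4aH)-one, via tertiary hydroperoxide 16 (not isolated)
Conditions: Co(acac)2 (20 mol %), PhSiH3, O2 (1 atm), THF, rt; then PPh3
Reagents that add atoms: dioxygen, O=O
Why: Mukaiyama hydration, in which hydrogen-atom transfer from a cobalt hydride to the terminal CH2 of the isopropenyl group (the only unhindered, comparatively electron-rich alkene) should give the tertiary C11 radical that is trapped by O2 and reduced to the alcohol, while the two trisubstituted enone alkenes of the ring react far more slowly.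

Step 9
Reactants: 17 (4aR,5R,6R)-6-(tert-butyldimethylsilyloxy)-3-(2-hydroxypropan-2-yl)-4a,5-dimethyl-5,6,7,8-tetrahydronaphthalen-2(4aH)-one
Product: 18 (4aR,5R,6R)-6-hydroxy-3-(2-hydroxypropan-2-yl)-4a,5-dimethyl-5,6,7,8-tetrahydronaphthalen-2(4aH)-one
Conditions: HF·pyridine, pyridine/THF, 0 °C to rt
Reagents that add atoms: none
Why: Fluoride cleavage of a secondary silyl ether under buffered conditions that should leave the dienone and the tertiary allylic alcohol untouched.

Step 10
Reactants: 19 prop-2-yn-1-ol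
Product: 22 (2Z)-2-methyl-3-(methylsulfanyl)prop-2-en-1-ol, via magnesium alkoxide 20 (not isolated), via alkenylmagnesium bromide 21 (not isolated)
Conditions: MeMgBr (3 equiv), CuI (10 mol %), THF, −10 °C to rt; then MeSSMe, 0 °C to rt; 1 M HCl
Reagents that add atoms: methylmagnesium bromide, C[Mg]Br; dimethyl disulfide, CSSC
Why: Copper-catalysed anti-carbomagnesiation of propargyl alcohol, in which the magnesium alkoxide directs methyl to C2 and holds magnesium on C3 cis to the CH2O group in a five-membered chelate, and sulfenylation of this alkenyl Grignard reagent by the disulfide should occur with retention to fix the Z geometry.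

Step 11
Reactants: 22 (2Z)-2-methyl-3-(methylsulfanyl)prop-2-en-1-ol
Product: 24 (2Z)-2-methyl-3-(methylsulfanyl)prop-2-enoic acid, via thioenal 23 (not isolated)
Conditions: TEMPO (20 mol %), PhI(OAc)2 (2.2 equiv), MeCN/H2O, rt
Reagents that add atoms: water, O
Why: Oxoammonium (TEMPO) oxidation of a primary allylic alcohol through the aldehyde hydrate to the acid, a method that tolerates thioethers, helped here by the low nucleophilicity of the vinylogous thioester sulfur.

Step 12
Reactants: 18 (4aR,5R,6R)-6-hydroxy-3-(2-hydroxypropan-2-yl)-4a,5-dimethyl-5,6,7,8-tetrahydronaphthalen-2(4aH)-one; 24 (2Z)-2-methyl-3-(methylsulfanyl)prop-2-enoic acid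
Product: 26 (1R,2R,8aR)-7-(2-hydroxypropan-2-yl)-1,8a-dimethyl-6-oxo-1,2,3,4,6,8a-hexahydronaphthalen-2-yl (2Z)-2-methyl-3-(methylsulfanyl)prop-2-enoate, via mixed anhydride 25 (not isolated)
Conditions: 24, 2,4,6-trichlorobenzoyl chloride, Et3N, THF, rt; then 18, DMAP, toluene, rt
Reagents that add atoms: none
Why: Yamaguchi esterification through the mixed anhydride, in which only the secondary equatorial C3 hydroxyl should be acylated (the tertiary C11 hydroxyl is too hindered) and the C3 configuration is retained because its C–O bond is not touched.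

**Compound list**

1 | (tert-butyldimethylsilyloxy)acetaldehyde | CC(C)(C)[Si](C)(C)OCC=O | starting material
2 | pent-1-en-3-one | C=CC(=O)CC | starting material
3 | (2R)-2-(tert-butyldimethylsilyloxy)-5-oxoheptanal | CC(C)(C)[Si](C)(C)O[C@@H](C=O)CCC(=O)CC | intermediate
4 | (4R)-4-(tert-butyldimethylsilyloxy)-3-hydroxy-2-methylcyclohexan-1-one (C2/C3 epimers) | CC(C)(C)[Si](C)(C)O[C@@H]1CCC(=O)C(C)C1O | intermediate
5 | (4R)-4-(tert-butyldimethylsilyloxy)-2-methylcyclohex-2-en-1-one | CC(C)(C)[Si](C)(C)O[C@@H]1CCC(=O)C(C)=C1 | intermediate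
6 | tert-butyl{[(1R,2R)-2,3-dimethyl-4-(trimethylsilyloxy)cyclohex-3-en-1-yl]oxy}dimethylsilane | CC(C)(C)[Si](C)(C)O[C@@H]1CCC(O[Si](C)(C)C)=C(C)[C@H]1C | intermediate
7 | (2S,3R,4R)-4-(tert-butyldimethylsilyloxy)-2-(dimethoxymethyl)-2,3-dimethylcyclohexan-1-one | CC(C)(C)[Si](C)(C)O[C@@H]1CCC(=O)[C@](C)(C(OC)OC)[C@H]1C | intermediate
8 | 4-methylpent-3-en-2-one (mesityl oxide) | CC(=O)C=C(C)C | starting material
9 | lithium 4-methylpenta-1,3-dien-2-olate | [Li+].[O-]C(=C)C=C(C)C | intermediate
10 | dichlorocerium 4-methylpenta-1,3-dien-2-olate | C=C(O[Ce](Cl)Cl)C=C(C)C | intermediate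
11 | 1-[(1RS,2R,3R,4R)-4-(tert-butyldimethylsilyloxy)-2-(dimethoxymethyl)-1-hydroxy-2,3-dimethylcyclohexyl]-4-methylpent-3-en-2-one | CC(C)(C)[Si](C)(C)O[C@@H]1CCC(O)(CC(=O)C=C(C)C)[C@](C)(C(OC)OC)[C@H]1C | intermediate
12 | 1-[(2R,3R,4R)-4-(tert-butyldimethylsilyloxy)-2-(dimethoxymethyl)-2,3-dimethylcyclohexylidene]-4-methylpent-3-en-2-one (E/Z mixture) | CC(C)(C)[Si](C)(C)O[C@@H]1CCC(=CC(=O)C=C(C)C)[C@](C)(C(OC)OC)[C@H]1C | intermediate
13 | (1R,5R,6R)-5-(tert-butyldimethylsilyloxy)-1,6-dimethyl-2-(4-methyl-2-oxopent-3-en-1-ylidene)cyclohexane-1-carbaldehyde (E/Z mixture) | CC(C)(C)[Si](C)(C)O[C@@H]1CCC(=CC(=O)C=C(C)C)[C@](C)(C=O)[C@H]1C | intermediate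
14 | (4aR,5R,6R)-6-(tert-butyldimethylsilyloxy)-4-hydroxy-4a,5-dimethyl-3-(prop-1-en-2-yl)-4,4a,5,6,7,8-hexahydronaphthalen-2(3H)-one (C3/C4 epimers) | CC(C)(C)[Si](C)(C)O[C@@H]1CCC2=CC(=O)C(C(C)=C)C(O)[C@]2(C)[C@H]1C | intermediate
15 | (4aR,5R,6R)-6-(tert-butyldimethylsilyloxy)-4a,5-dimethyl-3-(prop-1-en-2-yl)-5,6,7,8-tetrahydronaphthalen-2(4aH)-one | CC(C)(C)[Si](C)(C)O[C@@H]1CCC2=CC(=O)C(C(C)=C)=C[C@]2(C)[C@H]1C | intermediate
16 | (4aR,5R,6R)-6-(tert-butyldimethylsilyloxy)-3-(2-hydroperoxypropan-2-yl)-4a,5-dimethyl-5,6,7,8-tetrahydronaphthalen-2(4aH)-one | CC(C)(C)[Si](C)(C)O[C@@H]1CCC2=CC(=O)C(C(C)(C)OO)=C[C@]2(C)[C@H]1C | intermediate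
17 | (4aR,5R,6R)-6-(tert-butyldimethylsilyloxy)-3-(2-hydroxypropan-2-yl)-4a,5-dimethyl-5,6,7,8-tetrahydronaphthalen-2(4aH)-one | CC(C)(C)[Si](C)(C)O[C@@H]1CCC2=CC(=O)C(C(C)(C)O)=C[C@]2(C)[C@H]1C | intermediate
18 | (4aR,5R,6R)-6-hydroxy-3-(2-hydroxypropan-2-yl)-4a,5-dimethyl-5,6,7,8-tetrahydronaphthalen-2(4aH)-one | O[C@@H]1CCC2=CC(=O)C(C(C)(C)O)=C[C@]2(C)[C@H]1C | intermediate
19 | prop-2-yn-1-ol | C#CCO | starting material
20 | bromomagnesium prop-2-yn-1-olate | C#CCO[Mg]Br | intermediate
21 | bromomagnesium (2Z)-3-(bromomagnesio)-2-methylprop-2-en-1-olate | Br[Mg]/C=C(/C)CO[Mg]Br | intermediate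
22 | (2Z)-2-methyl-3-(methylsulfanyl)prop-2-en-1-ol | CS/C=C(/C)CO | intermediate
23 | (2Z)-2-methyl-3-(methylsulfanyl)prop-2-enal | CS/C=C(/C)C=O | intermediate
24 | (2Z)-2-methyl-3-(methylsulfanyl)prop-2-enoic acid | CS/C=C(/C)C(=O)O | intermediate
25 | (2Z)-2-methyl-3-(methylsulfanyl)prop-2-enoic 2,4,6-trichlorobenzoic anhydride | CS/C=C(/C)C(=O)OC(=O)c1c(Cl)cc(Cl)cc1Cl | intermediate
26 | (1R,2R,8aR)-7-(2-hydroxypropan-2-yl)-1,8a-dimethyl-6-oxo-1,2,3,4,6,8a-hexahydronaphthalen-2-yl (2Z)-2-methyl-3-(methylsulfanyl)prop-2-enoate | CS/C=C(/C)C(=O)O[C@@H]1CCC2=CC(=O)C(C(C)(C)O)=C[C@]2(C)[C@H]1C | target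

**Step count and risks**

Total step count: 12. Longest linear sequence: 10 steps (steps 1–9 and 12).

Step 8 (hydration). What may go wrong: the radical formed by hydrogen-atom transfer is an allyl radical spread over C11 and C6, so oxygen may be captured at the C6 terminus; hydrogen-atom transfer to the dienone alkenes may also cause over-reduction. Fallback: a polar Markovnikov hydration in place of the radical one. It sets out from 15: oxymercuration with Hg(OAc)2 in THF/H2O should give the β-hydroxyalkylmercury acetate F1, water adding at the tertiary C11 end of the mercurinium ion. Reductive demercuration with NaBH4 in aqueous NaOH at 0 °C, with short contact so that the dienone is not reduced, comes back to the route at 17.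

Step 5 (aldol addition to the hindered ketone). What may go wrong: proton transfer from the ketone to the enolate instead of addition, and retro-aldol cleavage of the tertiary aldolate before or during the quench. Fallback: an irreversible acetylide addition in place of the aldol addition. It sets out from 7: 2-methylpent-1-en-4-yne F2 (from ethynylmagnesium bromide and 3-chloro-2-methylprop-1-ene with CuCl catalysis) is lithiated with n-BuLi and added to 7 to give the propargylic alcohol F3. Meyer–Schuster rearrangement with (Ph3P)AuNTf2 and MeOH in toluene, followed by PPTS in wet acetone, should give the enone aldehyde F4 as an E/Z mixture. F4 carries an acidic C7 methylene, should reach the same dienolate under the conditions of step 7, and comes back to the route at 15.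

Step 1 (enamine Michael addition). What may go wrong: self-aldol reaction of the α-silyloxy aldehyde in competition with the Michael addition, and loss of enantiomeric purity by enolisation of the α-silyloxy aldehyde before ring closure in step 2. Fallback: C3 is set by ketone reduction instead of C–C bond formation. This fallback does not use 1–4; it sets out from purchased 1,4-dioxaspiro[4.5]dec-6-en-8-one F5 and comes back to the route at 5. Noyori transfer hydrogenation with RuCl(p-cymene)[(R,R)-TsDPEN] and HCO2H/Et3N should give (8R)-1,4-dioxaspiro[4.5]dec-6-en-8-ol F6. Silylation (TBSCl, imidazole, DMF) gives the silyl ether F7, and ketal hydrolysis (PPTS, wet acetone) gives (4R)-4-(tert-butyldimethylsilyloxy)cyclohex-2-en-1-one F8. α-Iodination (I2, pyridine, CH2Cl2) gives the iodoenone F9, and Suzuki coupling with MeB(OH)2 (Pd(dppf)Cl2, K3PO4, dioxane/H2O) gives 5.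

**Further compounds**

F1 | step 8 | {2-[(4aR,5R,6R)-6-(tert-butyldimethylsilyloxy)-4a,5-dimethyl-2-oxo-2,4a,5,6,7,8-hexahydronaphthalen-3-yl]-2-hydroxypropyl}mercury acetate | CC(C)(C)[Si](C)(C)O[C@@H]1CCC2=CC(=O)C(C(C)(O)C[Hg]OC(C)=O)=C[C@]2(C)[C@H]1C
F2 | step 5 | 2-methylpent-1-en-4-yne | C#CCC(C)=C
F3 | step 5 | (1RS,2R,3R,4R)-4-(tert-butyldimethylsilyloxy)-2-(dimethoxymethyl)-2,3-dimethyl-1-(4-methylpent-4-en-1-yn-1-yl)cyclohexan-1-ol | CC(C)(C)[Si](C)(C)O[C@@H]1CCC(O)(C#CCC(C)=C)[C@](C)(C(OC)OC)[C@H]1C
F4 | step 5 | (1R,5R,6R)-5-(tert-butyldimethylsilyloxy)-1,6-dimethyl-2-(4-methyl-2-oxopent-4-en-1-ylidene)cyclohexane-1-carbaldehyde (E/Z mixture) | CC(C)(C)[Si](C)(C)O[C@@H]1CCC(=CC(=O)CC(C)=C)[C@](C)(C=O)[C@H]1C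
F5 | step 1 | 1,4-dioxaspiro[4.5]dec-6-en-8-one (purchased) | O=C1CCC2(OCCO2)C=C1
F6 | step 1 | (8R)-1,4-dioxaspiro[4.5]dec-6-en-8-ol | O[C@@H]1CCC2(OCCO2)C=C1
F7 | step 1 | tert-butyl{[(8R)-1,4-dioxaspiro[4.5]dec-6-en-8-yl]oxy}dimethylsilane | CC(C)(C)[Si](C)(C)O[C@@H]1CCC2(OCCO2)C=C1
F8 | step 1 | (4R)-4-(tert-butyldimethylsilyloxy)cyclohex-2-en-1-one | CC(C)(C)[Si](C)(C)O[C@@H]1CCC(=O)C=C1
F9 | step 1 | (4R)-4-(tert-butyldimethylsilyloxy)-2-iodocyclohex-2-en-1-one | CC(C)(C)[Si](C)(C)O[C@@H]1CCC(=O)C(I)=C1
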